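**Retrosynthetic overview**

- Feature used: the adjacent pyrrole carbons C2 and C3 of the indole both carry SMe. Both sulfur atoms can therefore enter on one carbon (the future C3) as a dithioacetal, and one of them is moved to C2 at the end.
- 13 ⇐ 12: acid-induced 1,2-shift of one SMe from C3 to C2 of a 3,3-bis(methylthio)-3H-indole, with aromatisation.
- 12 ⇐ 9: the C2–C3 bond is made by adding the dithioacetal carbanion to the ortho-isocyanide carbon. This closes the pyrrole ring, the only ring formed; the dibrominated benzene ring comes with 1.
- 9 ⇐ 7 ⇐ 6 ⇐ 4 ⇐ 1: formylation and dehydration of the aniline, nitro reduction, dithioacetal formation with two equivalents of methanethiol, and conversion of the methyl group of 1 into the aldehyde through the enamine.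

Key step: step 7

Assumption: 2,4-dibromo-6-nitrotoluene (1) is taken as a catalogue compound; if it had to be made, bromination of 4-bromo-2-nitrotoluene with NBS in H2SO4 should go to the position ortho to methyl and meta to nitro.

**Route**

Step 1
Reactants: 1 2,4-dibromo-6-nitrotoluene; 2 N,N-dimethylformamide dimethyl acetal
Product: 3 (E)-2-(2,4-dibromo-6-nitrophenyl)-N,N-dimethylethen-1-amine
Conditions: DMF, 110 °C
Reagents that add atoms: none
Why: The methyl group is acidified by the ortho-nitro group and condenses with the formamide acetal (first stage of the Leimgruber–Batcho sequence), and the trans enamine is the thermodynamic isomer.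

Step 2
Reactants: 3 (E)-2-(2,4-dibromo-6-nitrophenyl)-N,N-dimethylethen-1-amine
Product: 4 2,4-dibromo-6-nitrobenzaldehyde
Conditions: NaIO4 (3 equiv), THF/H2O (1:1), rt
Reagents that add atoms: NaIO4, [Na+].[O-]I(=O)(=O)=O
Why: Periodate cleaves the electron-rich enamine C=C bond (oxidative cleavage of a Leimgruber–Batcho enamine to the ortho-nitrobenzaldehyde), while the nitro group and the aryl bromides are inert.

Step 3
Reactants: 4 2,4-dibromo-6-nitrobenzaldehyde; 5 methanethiol (first equivalent)
Product: 6 1,5-dibromo-2-[bis(methylthio)methyl]-3-nitrobenzene
Conditions: MeSH (2.5 equiv, condensed), BF3·OEt2 (cat.), CH2Cl2, −20 °C → rt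
Reagents that add atoms: methanethiol (second equivalent), CS
Why: Lewis-acid-catalysed dithioacetal formation, in which the electron-poor aldehyde takes up the first thiol as the hemithioacetal, BF3 promotes loss of water to the thionium ion, and the second equivalent of thiol adds to it.

Step 4
Reactants: 6 1,5-dibromo-2-[bis(methylthio)methyl]-3-nitrobenzene
Product: 7 3,5-dibromo-2-[bis(methylthio)methyl]aniline
Conditions: Fe powder, NH4Cl, EtOH/H2O (4:1), 75 °C
Reagents that add atoms: none
Why: Béchamp-type nitro reduction under near-neutral conditions, which is not poisoned by sulfur, does not touch C–Br bonds and does not hydrolyse the dithioacetal.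

Step 5
Reactants: 7 3,5-dibromo-2-[bis(methylthio)methyl]aniline
Product: 8 N-{3,5-dibromo-2-[bis(methylthio)methyl]phenyl}formamide
Conditions: HCO2H, Ac2O, 55 °C; then 7, THF, 0 °C → rt
Reagents that add atoms: acetic formic anhydride, CC(=O)OC=O (made in the flask from formic acid and acetic anhydride)
Why: N-formylation by the mixed anhydride, which transfers the formyl group selectively and is reactive enough for an ortho-substituted, electron-poor aniline.

Step 6
Reactants: 8 N-{3,5-dibromo-2-[bis(methylthio)methyl]phenyl}formamide
Product: 9 1,5-dibromo-2-[bis(methylthio)methyl]-3-isocyanobenzene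
Conditions: POCl3 (1.1 equiv), Et3N (excess), CH2Cl2, −20 → 0 °C; aq. Na2CO3 work-up
Reagents that add atoms: none
Why: Ugi-type dehydration of a formamide to the isocyanide (O-phosphorylation, then base-induced elimination), run in a basic medium that protects both the dithioacetal and the isocyanide.

Step 7
Reactants: 9 1,5-dibromo-2-[bis(methylthio)methyl]-3-isocyanobenzene
Product: 12 4,6-dibromo-3,3-bis(methylthio)-3H-indole, via dithioacetal benzyllithium 10 (not isolated), via 2-lithio-3H-indole 11 (not isolated)
Conditions: 9 added slowly to LiN(i-Pr)2 (1.1 equiv), THF, −78 °C, then −78 → −40 °C; AcOH, −78 °C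
Reagents that add atoms: none
Why: Proposed new method: LiN(i-Pr)2 removes the one C–H that is flanked by two sulfur atoms and the aryl ring, and the tertiary carbanion 10 adds to the divalent isocyanide carbon, which makes the C2–C3 bond and gives the imidoyl lithium 11; as C3 is fully substituted, no shift to an N-metalated indole is open, so C2 takes up a proton from i-Pr2NH in the flask or from AcOH at the quench. The closest known reaction type is the Ito–Saegusa indole synthesis (ring closure of ortho-lithiomethyl aryl isocyanides with the same base), together with the α-addition of carbanions to isocyanides that gives metalated aldimines; new here are the bis(methylthio)-stabilised tertiary carbanion and a 3H-indole as the product. The five-membered N1–C2–C3–C3a–C7a ring closes in the 5-endo-dig mode. No stereocentre is formed, since C3 carries two identical SMe groups. The step needs metalation at the dithioacetal carbon and not at the ring C–H between the two bromines, no bromine–lithium exchange and no amide addition to the isocyanide: the dithioacetal C–H is the more acidic by several pKa units, an amide base does not exchange aryl bromides, the hindered amide at −78 °C should not add to the ortho-substituted isocyanide, and any aryllithium formed between the bromines (stable at −78 °C) can hand its charge back through i-Pr2NH to the benzylic site, from which the closure removes it for good.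

Step 8
Reactants: 12 4,6-dibromo-3,3-bis(methylthio)-3H-indole
Product: 13 4,6-dibromo-2,3-bis(methylthio)-1H-indole
Conditions: CF3CO2H (1.5 equiv), CH2Cl2, 0 °C → rt, short reaction time; aq. NaHCO3
Reagents that add atoms: none
Why: Acid-induced 1,2-sulfenyl shift of a 3,3-bis(alkylthio)-3H-indolium ion (the pathway known from the second sulfenylation of 3-(alkylthio)indoles, a sulfur analogue of the Plancher rearrangement): N-protonation makes C2 electrophilic, one SMe bridges C2 and C3 as an episulfonium ion and opens toward C2, and loss of the C2 proton gives the aromatic 1H-indole, helped by relief of the clash between the C3 substituents and the C4 bromine.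

**Compound list**

1 | 2,4-dibromo-6-nitrotoluene | Cc1c(Br)cc(Br)cc1[N+](=O)[O-] | starting material
2 | N,N-dimethylformamide dimethyl acetal | COC(OC)N(C)C | starting material
3 | (E)-2-(2,4-dibromo-6-nitrophenyl)-N,N-dimethylethen-1-amine | CN(C)/C=C/c1c(Br)cc(Br)cc1[N+](=O)[O-] | intermediate
4 | 2,4-dibromo-6-nitrobenzaldehyde | O=Cc1c(Br)cc(Br)cc1[N+](=O)[O-] | intermediate
5 | methanethiol | CS | starting material
6 | 1,5-dibromo-2-[bis(methylthio)methyl]-3-nitrobenzene | CSC(SC)c1c(Br)cc(Br)cc1[N+](=O)[O-] | intermediate
7 | 3,5-dibromo-2-[bis(methylthio)methyl]aniline | CSC(SC)c1c(Br)cc(Br)cc1N | intermediate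
8 | N-{3,5-dibromo-2-[bis(methylthio)methyl]phenyl}formamide | CSC(SC)c1c(Br)cc(Br)cc1NC=O | intermediate
9 | 1,5-dibromo-2-[bis(methylthio)methyl]-3-isocyanobenzene | CSC(SC)c1c(Br)cc(Br)cc1[N+]#[C-] | intermediate
10 | [(2,4-dibromo-6-isocyanophenyl)bis(methylthio)methyl]lithium | [Li]C(SC)(SC)c1c(Br)cc(Br)cc1[N+]#[C-] | intermediate
11 | 4,6-dibromo-2-lithio-3,3-bis(methylthio)-3H-indole | [Li]C1=Nc2cc(Br)cc(Br)c2C1(SC)SC | intermediate
12 | 4,6-dibromo-3,3-bis(methylthio)-3H-indole | CSC1(SC)C=Nc2cc(Br)cc(Br)c21 | intermediate
13 | 4,6-dibromo-2,3-bis(methylthio)-1H-indole | CSc1[nH]c2cc(Br)cc(Br)c2c1SC | target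

Total step count: 8
Longest linear sequence: 8 steps

**Steps most likely to fail**

1. Step 7. The amide base may metalate the ring C–H between the two bromines faster than the hindered dithioacetal C–H, and LiBr loss from that aryllithium on warming would destroy the material. The hindered, doubly sulfur-stabilised carbanion may also add too slowly to the isocyanide, the closure may be reversible and lie on the open side, or the amide may add to the isocyanide instead. The fallback puts the sulfur atoms on a preformed indole by known chemistry; it sets out from enamine 3 and comes back to the route at 12. Fe in AcOH at 80 °C reduces the nitro group, and the aniline closes onto the enamine with loss of dimethylamine (second stage of the Leimgruber–Batcho indole synthesis) to give 4,6-dibromo-1H-indole F1. MeSCl (prepared beforehand from MeSSMe and SO2Cl2) in CH2Cl2 at −78 → 0 °C sulfenylates C3 to give 4,6-dibromo-3-(methylthio)-1H-indole F2. A second equivalent of MeSCl attacks C3 again and gives 12 as its hydrochloride, which should rearrange in the same flask as in step 8 to 13.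

2. Step 8. Instead of the intramolecular shift, a sulfenyl group may be passed between molecules (disproportionation to mono- and tris-sulfides), or the 2-unsubstituted 3H-indole may oligomerise or be opened hydrolytically before it rearranges. The fallback forms the C2–S bond without any cationic shift; it sets out from 12 and comes back at 13. S8 with Et3N in DMF at 80 °C should convert the aldimine C–H into the thiolactam (Kindler-type thionation), giving 4,6-dibromo-3,3-bis(methylthio)indoline-2-thione F3. MeI and K2CO3 in acetone S-methylate it to 4,6-dibromo-2,3,3-tris(methylthio)-3H-indole F4. NaSMe in THF/MeOH at 0 °C then attacks one sulfur at C3, MeSSMe leaves, and the aromatic indolide is protonated to 13 (the reverse of an indolide sulfenylation by a disulfide, driven by aromatisation).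

3. Step 3. The aldehyde is flanked by two ortho substituents and is electron-poor, so the condensation may stop at the hemithioacetal because ionisation to the thionium ion is slow, and the volatile thiol may escape before the second equivalent has added. The fallback makes both C–S bonds by substitution instead of carbonyl condensation; it sets out from 1 and comes back at 6. NBS with azobisisobutyronitrile in PhCF3 at reflux brominates the methyl group to give 1,5-dibromo-2-(bromomethyl)-3-nitrobenzene F5. NaSMe in THF at 0 °C gives 1,5-dibromo-2-[(methylthio)methyl]-3-nitrobenzene F6. NCS in CH2Cl2 at 0 °C chlorinates the benzylic carbon next to sulfur to give 1,5-dibromo-2-[chloro(methylthio)methyl]-3-nitrobenzene F7, which is treated in the same flask with MeSH and Et3N to give 6.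

**Further compounds**

F1 | step 7 | 4,6-dibromo-1H-indole | Brc1cc(Br)c2cc[nH]c2c1
F2 | step 7 | 4,6-dibromo-3-(methylthio)-1H-indole | CSc1c[nH]c2cc(Br)cc(Br)c12
F3 | step 8 | 4,6-dibromo-3,3-bis(methylthio)indoline-2-thione | CSC1(SC)C(=S)Nc2cc(Br)cc(Br)c21
F4 | step 8 | 4,6-dibromo-2,3,3-tris(methylthio)-3H-indole | CSC1=Nc2cc(Br)cc(Br)c2C1(SC)SC
F5 | step 3 | 1,5-dibromo-2-(bromomethyl)-3-nitrobenzene | BrCc1c(Br)cc(Br)cc1[N+](=O)[O-]
F6 | step 3 | 1,5-dibromo-2-[(methylthio)methyl]-3-nitrobenzene | CSCc1c(Br)cc(Br)cc1[N+](=O)[O-]
F7 | step 3 | 1,5-dibromo-2-[chloro(methylthio)methyl]-3-nitrobenzene | CSC(Cl)c1c(Br)cc(Br)cc1[N+](=O)[O-]
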